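(The earlier runs and the new flask stem from a simulated flask with made-up constants.)

Give this flask 1.0 h, and turn the question round: what would keep substrate ahead of product?

in all of them: free catalyst 5 mol%

|  | substrate | coupling partner | remark | time |
|---|---|---|---|---|
| elm | 6.7 mM | 3 equiv | run made earlier |  |
| birch | 15 mM | 3 equiv | run made earlier |  |
| larch | 10 mM | 6 equiv | run made earlier |  |
| flask | 10 mM | 3.00 equiv |  | 1.0 h |

| run | time / min | catalyst intermediate A / % | catalyst intermediate B / % | product / % | catalyst intermediate C / % | substrate / % |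
|---|---|---|---|---|---|---|
| elm | 6.00 | 0 | 2.9 | 2.9 | 0.8 | 94.2 |
| elm | 15.0 | 0.6 | 1.0 | 9.9 | 0 | 87.0 |
| elm | 20.0 | 0.6 | 2.5 | 15.8 | 0 | 84.3 |
| elm | 30.0 | 0 | 1.8 | 20.6 | 0 | 75.3 |
| elm | 40.0 | 0.5 | 0.9 | 29.0 | 1.2 | 69.6 |
| elm | 50.0 | 0 | 1.1 | 34.1 | 1.0 | 64.2 |
| birch | 4.00 | 0.2 | 1.6 | 3.7 | 0.5 | 91.9 |
| birch | 6.00 | 0.3 | 0.2 | 7.8 | 0.7 | 90.3 |
| birch | 8.00 | 1.2 | 1.4 | 12.3 | 0 | 88.0 |
| birch | 15.0 | 2.0 | 2.5 | 21.4 | 0.1 | 76.9 |
| birch | 20.0 | 0 | 0.5 | 26.7 | 0.2 | 71.2 |
| birch | 30.0 | 0.8 | 2.1 | 39.1 | 0.1 | 58.0 |
| birch | 50.0 | 0.5 | 1.8 | 59.5 | 1.0 | 39.0 |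
| larch | 10.0 | 1.4 | 0.3 | 13.2 | 0 | 87.3 |
| larch | 20.0 | 0.7 | 1.6 | 25.0 | 0 | 75.1 |
| larch | 30.0 | 0 | 0.7 | 33.3 | 0.3 | 62.9 |
| larch | 40.0 | 0 | 0.4 | 45.2 | 0.9 | 53.9 |
| larch | 50.0 | 1.1 | 1.1 | 52.5 | 0 | 44.1 |

(standard deviation of a reading: 1 percentage point)

- the earlier runs were read with a standard deviation of 1 percentage point
- steps thought possible: substrate + free catalyst <-> catalyst intermediate A; catalyst intermediate A -> catalyst intermediate B; coupling partner + catalyst intermediate B -> catalyst intermediate C; catalyst intermediate C -> free catalyst + product; coupling partner <-> dormant form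

- the species that holds most of what was charged as substrate, at 1.0 h (product / catalyst intermediate C / substrate / catalyst intermediate B / catalyst intermediate A)
- the largest share itself, whichever of these holds it, in percent of the substrate charged

The catalyst forms can hold at most 5 mol% of the substrate, so the lead passes to product close to where one substrate half-life has run. Substrate therefore stays ahead if the flask gets fewer than one half-life.

Divide the logarithm of the substrate fraction left in the birch run by that in the elm run, both read at 50.0 min, and time drops out. The ratio is 2.12 against a charge ratio of 2.24. At 3 equiv and 5 mol%, then, these two readings, taken as pseudo-first-order loss, give a constant nearly proportional to the charge.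

Scaled by charge and time to this flask, the elm reading gives 1.15 half-lives and the birch reading 1.09. I carry their mean, 1.12, as the half-life count: the substrate half-lives a run gets, taken to grow with charge times time at fixed equivalents and loading. The flask stands 0.120 above the count of one, so my reckoning leaves 46.1% of the substrate and puts product narrowly ahead.

The forecast gives product at 51%, in its words “Product narrowly leads”. The flask gives product at 53.2%, with substrate at 45.0%.

    substrate + free catalyst ⇌ catalyst intermediate A (K = 83.0 M⁻¹, k = 1.29 M⁻¹ s⁻¹)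
    catalyst intermediate A → catalyst intermediate B (k = 0.0244 s⁻¹)
    coupling partner + catalyst intermediate B → catalyst intermediate C (k = 0.375 M⁻¹ s⁻¹)
    catalyst intermediate C → free catalyst + product (k = 1.14 s⁻¹)
    coupling partner ⇌ dormant form (K = 0.0800, k = 2.41 × 10⁻⁴ s⁻¹)

That substrate figure makes the flask's count 1.15, and product and substrate hold the same at 0.890 of its substrate charge. In the flask at 0.426 h, catalyst intermediate B is made at 0.992 of the rate at which it is used up, each step taken net. Carried to a further flask charged with 2.5 mM of substrate, same equivalents, loading and time, the count becomes 0.279 and leaves 82.4%; that flask keeps 81% of its substrate charge unbound.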